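**Retrosynthetic overview**

- The target is acyclic and achiral. The plan rests on the C1–C2 unit (ester carbonyl C1 and its α-methylene C2), treated as the two-carbon acetate unit that is added last to a C24 chain.
- Disconnection at C2–C3: benzyl hexacosanoate ⇐ benzyl 3-oxohexacosanoate (7) ⇐ tetracosanoyl imidazolide (3) + benzyl hydrogen malonate (4), by a decarboxylative Claisen condensation.
- The C3 oxygen is then removed in the order of fatty acid biosynthesis (C=O → CHOH → C2=C3 → CH2–CH2) with reagents that leave the benzyl ester intact.
- No ring is formed at any stage. The benzyl ester comes in with the malonate, so no late esterification is needed.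

Key step: step 2

Remark: the carbinol carbon C3 of compounds 8 and 9 is formed racemic and is erased in step 4, so no stereocontrol is planned.

**Step 1**
Reactants: 1 tetracosanoic acid; 2 1,1'-carbonyldiimidazole
Product: 3 1-(imidazol-1-yl)tetracosan-1-one
Conditions: CDI (1.05 equiv), THF, 45 °C until gas evolution stops; evaporate, use the crude solid under N2
Reagents that add atoms: 1,1'-carbonyldiimidazole (compound 2), O=C(n1ccnc1)n1ccnc1
Why: Carboxylic acid activation by acyl substitution on CDI, where the mixed anhydride collapses with loss of CO2 to the N-acyl imidazole, and the saturated chain has no competing functional group.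

**Step 2**
Reactants: 3 1-(imidazol-1-yl)tetracosan-1-one; 4 3-(benzyloxy)-3-oxopropanoic acid (benzyl hydrogen malonate)
Product: 7 benzyl 3-oxohexacosanoate, via magnesium malonate enolate 5 (not isolated), via magnesium acylmalonate 6 (not isolated)
Conditions: 4 (2 equiv), MgCl2 (2.2 equiv), Et3N (4.5 equiv), THF/MeCN, 25 °C, 2 h; then 3 in warm THF, 45 °C, 16 h; 1 M HCl work-up
Reagents that add atoms: none
Why: Triethylamine removes both the carboxylic proton and the C2 proton of 4 once its two oxygens are chelated to divalent magnesium, and the chelated enolate 5 attacks the acyl carbon of 3 at carbon, expelling imidazolide to give the acylmalonate chelate 6; protonation on acidic work-up and loss of CO2 through a six-membered transition state then give the β-keto ester 7 with the new C2–C3 bond. The closest known reaction type is the decarboxylative Claisen condensation of magnesium malonate half esters with acyl imidazoles, the laboratory counterpart of the ketosynthase step of fatty acid biosynthesis. No ring is closed and no stereocenter is created. The step needs C-acylation over O-acylation and single over double acylation: the magnesium chelate ties up both oxygens and leaves carbon as the nucleophilic site, and 6 is a stabilised tricarbonyl chelate that should not react with a second acyl imidazole. Loss of CO2 makes the condensation irreversible, and the nearly neutral medium should leave the benzyl ester intact while the saturated C24 acyl donor offers no other reactive site.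

**Step 3**
Reactants: 7 benzyl 3-oxohexacosanoate
Product: 8 benzyl 3-hydroxyhexacosanoate (racemic at C3)
Conditions: NaBH4 (0.5 equiv), THF/EtOH 5:1, 0 °C to 20 °C, short reaction time; aq. NH4Cl
Reagents that add atoms: none
Why: Chemoselective borohydride reduction of the ketone of a β-keto ester, where the ketone is far more electrophilic than the ester and the limited hydride charge and low temperature should prevent over-reduction to the 1,3-diol and ester exchange; the C3 carbinol forms as a racemate, which is inconsequential.

**Step 4**
Reactants: 8 benzyl 3-hydroxyhexacosanoate
Product: 10 benzyl (2E)-hexacos-2-enoate, via mesylate 9 (not isolated)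
Conditions: MsCl (1.3 equiv), Et3N (2 equiv), CH2Cl2, 0 °C, 1 h; then DBU (1.5 equiv), 20 °C
Reagents that add atoms: none
Why: Sulfonylation of the secondary alcohol followed by E1cB elimination through the ester enolate should give the conjugated E-enoate as the thermodynamically preferred isomer, and the alkene geometry is irrelevant because the double bond is reduced in step 5.

**Step 5**
Reactants: 10 benzyl (2E)-hexacos-2-enoate
Product: 11 benzyl hexacosanoate
Conditions: [(Ph3P)CuH]6 (0.3 equiv of hexamer), H2O (5 equiv), degassed toluene/THF, 20 °C, argon; then air, filtration through silica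
Reagents that add atoms: none
Why: Conjugate (1,4) hydride reduction by the phosphine-stabilised hydride of monovalent copper delivers hydride to C3 and gives a copper enolate that water protonates at C2; this soft hydride should neither attack the ester carbonyl nor cleave the benzylic C–O bond, which hydrogenation over palladium would do.

**Compound list**

1 | tetracosanoic acid | CCCCCCCCCCCCCCCCCCCCCCCC(=O)O | starting material
2 | 1,1'-carbonyldiimidazole | O=C(n1ccnc1)n1ccnc1 | starting material
3 | 1-(imidazol-1-yl)tetracosan-1-one | CCCCCCCCCCCCCCCCCCCCCCCC(=O)n1ccnc1 | intermediate
4 | 3-(benzyloxy)-3-oxopropanoic acid (benzyl hydrogen malonate) | OC(=O)CC(=O)OCc1ccccc1 | starting material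
5 | magnesium chelate of the doubly deprotonated benzyl hydrogen malonate (magnesium malonate enolate) | [Mg+2].[O-]C(=O)C=C([O-])OCc1ccccc1 | intermediate
6 | magnesium chelate of benzyl 2-carboxylato-3-oxohexacosanoate (magnesium acylmalonate, enolate form) | CCCCCCCCCCCCCCCCCCCCCCCC([O-])=C(C(=O)[O-])C(=O)OCc1ccccc1.[Mg+2] | intermediate
7 | benzyl 3-oxohexacosanoate | CCCCCCCCCCCCCCCCCCCCCCCC(=O)CC(=O)OCc1ccccc1 | intermediate
8 | benzyl 3-hydroxyhexacosanoate, racemic | CCCCCCCCCCCCCCCCCCCCCCCC(O)CC(=O)OCc1ccccc1 | intermediate
9 | benzyl 3-(methanesulfonyloxy)hexacosanoate, racemic | CCCCCCCCCCCCCCCCCCCCCCCC(OS(C)(=O)=O)CC(=O)OCc1ccccc1 | intermediate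
10 | benzyl (2E)-hexacos-2-enoate | CCCCCCCCCCCCCCCCCCCCCCC/C=C/C(=O)OCc1ccccc1 | intermediate
11 | benzyl hexacosanoate | CCCCCCCCCCCCCCCCCCCCCCCCCC(=O)OCc1ccccc1 | target

**Step count**

Total steps: 5. Longest linear sequence: 5 steps, from tetracosanoic acid 1.

**Steps most likely to fail**

1. Step 2 (key step). The waxy C24 acyl imidazole may stay out of solution or be hydrolysed by adventitious water, and the half ester may decarboxylate early to benzyl acetate, so that C-acylation stays incomplete. Fallback, an acylketene route that sets out from 1 and returns at 7: tetracosanoic acid 1 would be condensed with 2,2-dimethyl-1,3-dioxane-4,6-dione (N,N'-dicyclohexylcarbodiimide, 4-dimethylaminopyridine, CH2Cl2, 0 °C to 20 °C) to give 5-(1-hydroxytetracosylidene)-2,2-dimethyl-1,3-dioxane-4,6-dione F1. Heating F1 with benzyl alcohol in toluene at about 100 °C should release acetone and CO2 and trap the acylketene as benzyl 3-oxohexacosanoate 7.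

2. Step 5. Hydride transfer to a β-alkyl enoate is slower than to an enone, so the air-sensitive copper hydride may decompose before conversion is complete, and any double-bond isomer that has moved out of conjugation would not be reduced at all. Fallback, which accepts loss of the benzyl group and restores it, sets out from 10 and returns at 11: hydrogenation of 10 (H2, 10% Pd/C, THF/EtOAc, 40 °C) should saturate the alkene and cleave the benzyl ester to give hexacosanoic acid F2. Alkylation of F2 with benzyl bromide (K2CO3, DMF/THF, 50 °C) should then give benzyl hexacosanoate 11.

3. Step 4. The base may move the double bond out of conjugation to the 3-enoate, or elimination of the mesylate may stop short. Fallback, a radical deoxygenation that bypasses the alkene, sets out from 8 and returns at 11: alcohol 8 would be acylated with phenyl chlorothionoformate (pyridine, CH2Cl2, 0 °C to 20 °C) to give benzyl 3-[(phenoxycarbonothioyl)oxy]hexacosanoate F3. Barton–McCombie deoxygenation of F3 (Bu3SnH, catalytic AIBN, toluene, 100 °C) should give benzyl hexacosanoate 11 directly, since the tin radical chain does not touch the benzyl ester.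

**Further compounds**

F1 | step 2 | 5-(1-hydroxytetracosylidene)-2,2-dimethyl-1,3-dioxane-4,6-dione | CCCCCCCCCCCCCCCCCCCCCCCC(O)=C1C(=O)OC(C)(C)OC1=O
F2 | step 5 | hexacosanoic acid | CCCCCCCCCCCCCCCCCCCCCCCCCC(=O)O
F3 | step 4 | benzyl 3-[(phenoxycarbonothioyl)oxy]hexacosanoate, racemic | CCCCCCCCCCCCCCCCCCCCCCCC(OC(=S)Oc1ccccc1)CC(=O)OCc1ccccc1
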